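**Plan**

1. Numbering used throughout: ring C1 (C=O), C2=C3, C4 (OMe), C5H2, C6 (quaternary); side chain C7 (CHMe), C8 (CHOH–aryl, oxygen O8). The retrosynthesis first removes the C2=C3 unsaturation and then cuts C3–C4 of the saturated ketone.
2. The C1 carbonyl and the C4 methoxy carbon stand 1,4 (a homoaldol pattern), so C3–C4 can form from a C4 oxocarbenium ion (from CH(OMe)2) and a C1 homoenol. Because O8 is γ to C1, that homoenol can be a cyclopropane spiro-fused at C1 to a tetrahydrofuran O8–C1–C6–C7–C8.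
3. The tetrahydrofuran comes from a γ-lactone (methylenation, cyclopropanation). The lactone is cut at C6 into two enolate alkylations and further into a syn-crotylation of 3,4,5-trimethoxybenzaldehyde.
4. Forward order: crotylboration, hydroboration and oxidative lactonisation (lactone ring); two alkylations at C6; enol ether and spirocyclopropane; homoenol ring closure (cyclohexanone ring, tetrahydrofuran opened on hydrolysis); dehydrogenation to the enone.
5. Stereochemistry: C7 and C8 from the chiral phosphoric acid-catalysed (Z)-crotylboration; C6 from allylation of the lactone enolate anti to the C7 methyl group; C4 from the chair-like ring closure held by the tetrahydrofuran ring.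

Key step: step 9

Remark: the (R)-configured phosphoric acid is assumed to direct the crotyl group to the Re face of the aldehyde, as in its allylborations of aryl aldehydes (the (S)-acid would be used if the sense proves opposite). Lactones 10 to 12 are drawn as the major 3,4-trans isomers; that centre is re-enolised in step 6, so its configuration is of no consequence.

**Route**

Step 1
Reactants: 1 3,4,5-trimethoxybenzaldehyde; 2 (Z)-crotylboronic acid pinacol ester
Product: 4 (1R,2S)-2-methyl-1-(3,4,5-trimethoxyphenyl)but-3-en-1-ol, via pinacol borate ester 3 (not isolated)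
Conditions: (R)-3,3'-bis(2,4,6-triisopropylphenyl)-1,1'-binaphthyl-2,2'-diyl hydrogen phosphate (5 mol %), toluene, −30 °C; aq. NaHCO3 work-up
Reagents that add atoms: none
Why: Chiral phosphoric acid-catalysed crotylboration through a closed chair (Zimmerman–Traxler) transition state should turn the (Z)-boronate into the syn adduct, while the acid, hydrogen-bonded to the boronate oxygen and the formyl hydrogen, selects the Re face, setting C8 (R) and C7 (S).

Step 2
Reactants: 4 (1R,2S)-2-methyl-1-(3,4,5-trimethoxyphenyl)but-3-en-1-ol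
Product: 6 (1R,2S)-2-methyl-1-(3,4,5-trimethoxyphenyl)butane-1,4-diol, via B-alkyl-9-borabicyclononane 5 (not isolated)
Conditions: 9-borabicyclo[3.3.1]nonane (9-BBN-H, 2.2 equiv), THF, 0 °C to rt; then 3 M aq. NaOH, 30% H2O2, 0 °C to rt
Reagents that add atoms: hydrogen peroxide, OO
Why: Anti-Markovnikov hydroboration of the terminal alkene followed by oxidation with retention at carbon should give the primary alcohol without touching the two stereocentres.

Step 3
Reactants: 6 (1R,2S)-2-methyl-1-(3,4,5-trimethoxyphenyl)butane-1,4-diol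
Product: 8 (4S,5R)-4-methyl-5-(3,4,5-trimethoxyphenyl)oxolan-2-one, via lactol 7 (not isolated)
Conditions: 2,2,6,6-tetramethylpiperidin-1-oxyl (TEMPO, 0.2 equiv), PhI(OAc)2 (2.5 equiv), CH2Cl2, rt
Reagents that add atoms: none
Why: Oxoammonium-mediated oxidative lactonisation of a 1,4-diol: the primary alcohol is oxidised first, the aldehyde is trapped by the benzylic hydroxyl as the lactol, and this is oxidised to the cis-4-methyl-5-aryl lactone.

Step 4
Reactants: 8 (4S,5R)-4-methyl-5-(3,4,5-trimethoxyphenyl)oxolan-2-one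
Product: 10 (3S,4S,5R)-4-methyl-3-(prop-2-en-1-yl)-5-(3,4,5-trimethoxyphenyl)oxolan-2-one, via lithium enolate 9 (not isolated)
Conditions: LiN(iPr)2 (1.1 equiv), THF, −78 °C; then allyl bromide, −78 to −40 °C
Reagents that add atoms: allyl bromide, C=CCBr
Why: Kinetic lactone enolate alkylation should place the allyl group mainly trans to the methyl group.

Step 5
Reactants: 10 (3S,4S,5R)-4-methyl-3-(prop-2-en-1-yl)-5-(3,4,5-trimethoxyphenyl)oxolan-2-one
Product: 12 (3S,4S,5R)-3-(2,2-dimethoxyethyl)-4-methyl-5-(3,4,5-trimethoxyphenyl)oxolan-2-one, via aldehyde 11 (not isolated)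
Conditions: O3, CH2Cl2/MeOH (4:1), −78 °C (Sudan red 7B end point); Me2S, −78 °C to rt; then HC(OMe)3, TsOH·H2O (5 mol %), rt
Reagents that add atoms: methanol, CO; trimethyl orthoformate, COC(OC)OC
Why: Ozonolysis with reductive work-up (the alkene reacts far faster than the trimethoxyarene) followed by acid-catalysed acetalisation turns the allyl group into the protected two-carbon aldehyde arm that will become C5–C4.

Step 6
Reactants: 12 (3S,4S,5R)-3-(2,2-dimethoxyethyl)-4-methyl-5-(3,4,5-trimethoxyphenyl)oxolan-2-one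
Product: 14 (3R,4S,5R)-3-(2,2-dimethoxyethyl)-4-methyl-3-(prop-2-en-1-yl)-5-(3,4,5-trimethoxyphenyl)oxolan-2-one, via lithium enolate 13 (not isolated)
Conditions: LiN(iPr)2 (1.2 equiv), THF/DMPU, −78 °C; then allyl bromide, −78 to −20 °C
Reagents that add atoms: allyl bromide, C=CCBr
Why: In this alkylation of the trisubstituted lactone enolate, allyl bromide should enter anti to the neighbouring methyl group (and to the cis aryl group), which sets the quaternary centre C6 with allyl trans and the acetal arm cis to the methyl group.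

Step 7
Reactants: 14 (3R,4S,5R)-3-(2,2-dimethoxyethyl)-4-methyl-3-(prop-2-en-1-yl)-5-(3,4,5-trimethoxyphenyl)oxolan-2-one
Product: 15 (2R,3S,4R)-4-(2,2-dimethoxyethyl)-3-methyl-5-methylidene-4-(prop-2-en-1-yl)-2-(3,4,5-trimethoxyphenyl)oxolane
Conditions: Cp2TiMe2 (2.5 equiv), toluene, 65 °C, in the dark; filtration through basic alumina
Reagents that add atoms: dimethyltitanocene Cp2TiMe2, C[Ti](C)(C1C=CC=C1)C1C=CC=C1
Why: Petasis methylenation of the lactone carbonyl by thermally generated Cp2Ti=CH2 via an oxatitanacyclobutane should give the exocyclic enol ether, which cannot migrate into the ring because C6 is quaternary.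

Step 8
Reactants: 15 (2R,3S,4R)-4-(2,2-dimethoxyethyl)-3-methyl-5-methylidene-4-(prop-2-en-1-yl)-2-(3,4,5-trimethoxyphenyl)oxolane
Product: 16 (5R,6S,7R)-7-(2,2-dimethoxyethyl)-6-methyl-7-(prop-2-en-1-yl)-5-(3,4,5-trimethoxyphenyl)-4-oxaspiro[2.4]heptane
Conditions: Et2Zn (3 equiv), CH2I2 (3 equiv), CH2Cl2, 0 °C; pyridine, then aq. NaHCO3
Reagents that add atoms: diiodomethane, ICI
Why: In this Simmons–Smith (Furukawa) cyclopropanation the electrophilic zinc carbenoid should add to the electron-rich enol ether much faster than to the monosubstituted allyl alkene, and the spiro carbon formed is not a stereocentre.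

Step 9
Reactants: 16 (5R,6S,7R)-7-(2,2-dimethoxyethyl)-6-methyl-7-(prop-2-en-1-yl)-5-(3,4,5-trimethoxyphenyl)-4-oxaspiro[2.4]heptane
Product: 18 (2R,4S)-2-[(1R,2S)-1-hydroxy-1-(3,4,5-trimethoxyphenyl)propan-2-yl]-4-methoxy-2-(prop-2-en-1-yl)cyclohexan-1-one, via cyclic methyl ketal 17 (not isolated)
Conditions: Me3SiOTf (0.2 equiv), 2,6-di-tert-butyl-4-methylpyridine (0.3 equiv), CH2Cl2, −78 °C; then 0.1 M aq. HCl, THF, 0 °C
Reagents that add atoms: water, O
Why: Proposed new method: Me3SiOTf ionises the acetal to the (E)-methyl oxocarbenium ion at C4; the strained C1–C3 σ bond of the alkoxycyclopropane, raised in energy by the lone pair of ring oxygen O8 on C1, attacks it as a homoenol ether, so that C3–C4 forms as C1–C3 breaks and the charge ends on the five-membered oxocarbenium ion O8=C1, which takes methoxide back from Me3SiOMe to give ketal 17 (Me3SiOTf is regenerated) and is hydrolysed to γ-hydroxy ketone 18 (which may rest partly as its cyclic hemiketal). The closest known reaction type is the Lewis acid-mediated cyclisation of cyclopropanol silyl ethers (homoenols) onto acetal-derived oxocarbenium ions, a homo-Mukaiyama (Prins-type) process used for seven-membered carbocycles and oxepanes, together with the acid-induced ring opening of alkoxycyclopropanes; new here are the cyclic alkyl ether as donor group and the six-membered closure. The cyclohexane ring closes in a 6-(homoenol-endo)-exo-trig mode through a five-centre array C4–C5–C6–C1–C3 with front-side attack on the cyclopropane methylene. The new C4 stereocentre is controlled by the tetrahydrofuran ring, which holds C7 pseudo-equatorial and the allyl group axial on the forming chair, so that the oxocarbenium methoxy group goes equatorial to avoid the 1,3-diaxial contact with the allyl group and ends cis to C7 as in the target. The step needs chemoselectivity for the cyclopropane over the allyl π bond, the trimethoxyarene and O8; it is secured because only the cyclopropane path releases ring strain and leads directly to an oxocarbenium ion, whereas alkene attack would give a secondary cation, arene attack a seven-membered ring and O8 attack a strained bridged oxonium ion. Integrity of the benzylic C8–O8 bond is secured by the low temperature, the hindered pyridine base and the catalytic amount of silyl triflate.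

Step 10
Reactants: 18 (2R,4S)-2-[(1R,2S)-1-hydroxy-1-(3,4,5-trimethoxyphenyl)propan-2-yl]-4-methoxy-2-(prop-2-en-1-yl)cyclohexan-1-one
Product: 22 megaphone, via dilithium alkoxide enolate 19 (not isolated), via α-phenylselanyl ketone 20 (not isolated), via selenoxide 21 (not isolated)
Conditions: LiN(iPr)2 (2.3 equiv), THF, −78 to −30 °C; PhSeBr (1.05 equiv), −78 °C; then 30% H2O2, pyridine, CH2Cl2, 0 °C to rt
Reagents that add atoms: none
Why: In this selenoxide dehydrogenation the ketone can enolise only towards C2 (C6 is quaternary), the enolate is selenenylated at C2 faster than the alkene reacts, and the selenoxide undergoes syn-elimination towards C3 to give the 2-ene without touching any stereocentre.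

**Compound list**

1 | 3,4,5-trimethoxybenzaldehyde | COc1cc(C=O)cc(OC)c1OC | starting material
2 | (Z)-crotylboronic acid pinacol ester, 2-[(2Z)-but-2-en-1-yl]-4,4,5,5-tetramethyl-1,3,2-dioxaborolane | C/C=C\CB1OC(C)(C)C(C)(C)O1 | starting material
3 | pinacol borate ester of 4, 4,4,5,5-tetramethyl-2-{[(1R,2S)-2-methyl-1-(3,4,5-trimethoxyphenyl)but-3-en-1-yl]oxy}-1,3,2-dioxaborolane | C=C[C@H](C)[C@@H](OB1OC(C)(C)C(C)(C)O1)c2cc(OC)c(OC)c(OC)c2 | intermediate
4 | (1R,2S)-2-methyl-1-(3,4,5-trimethoxyphenyl)but-3-en-1-ol | C=C[C@H](C)[C@@H](O)c1cc(OC)c(OC)c(OC)c1 | intermediate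
5 | 9-[(3S,4R)-4-hydroxy-3-methyl-4-(3,4,5-trimethoxyphenyl)butyl]-9-borabicyclo[3.3.1]nonane | B1(CC[C@H](C)[C@@H](O)c2cc(OC)c(OC)c(OC)c2)C3CCCC1CCC3 | intermediate
6 | (1R,2S)-2-methyl-1-(3,4,5-trimethoxyphenyl)butane-1,4-diol | OCC[C@H](C)[C@@H](O)c1cc(OC)c(OC)c(OC)c1 | intermediate
7 | (4S,5R)-4-methyl-5-(3,4,5-trimethoxyphenyl)oxolan-2-ol (lactol, both anomers) | OC1C[C@H](C)[C@@H](O1)c2cc(OC)c(OC)c(OC)c2 | intermediate
8 | (4S,5R)-4-methyl-5-(3,4,5-trimethoxyphenyl)oxolan-2-one (methyl and aryl cis) | O=C1C[C@H](C)[C@@H](O1)c2cc(OC)c(OC)c(OC)c2 | intermediate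
9 | lithium enolate of 8 | [Li]OC1=C[C@H](C)[C@@H](O1)c2cc(OC)c(OC)c(OC)c2 | intermediate
10 | (3S,4S,5R)-4-methyl-3-(prop-2-en-1-yl)-5-(3,4,5-trimethoxyphenyl)oxolan-2-one | O=C1O[C@@H](c2cc(OC)c(OC)c(OC)c2)[C@@H](C)[C@@H]1CC=C | intermediate
11 | [(3S,4S,5R)-4-methyl-2-oxo-5-(3,4,5-trimethoxyphenyl)oxolan-3-yl]acetaldehyde | O=C1O[C@@H](c2cc(OC)c(OC)c(OC)c2)[C@@H](C)[C@@H]1CC=O | intermediate
12 | (3S,4S,5R)-3-(2,2-dimethoxyethyl)-4-methyl-5-(3,4,5-trimethoxyphenyl)oxolan-2-one | O=C1O[C@@H](c2cc(OC)c(OC)c(OC)c2)[C@@H](C)[C@@H]1CC(OC)OC | intermediate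
13 | lithium enolate of 12 | [Li]OC1=C(CC(OC)OC)[C@H](C)[C@@H](O1)c2cc(OC)c(OC)c(OC)c2 | intermediate
14 | (3R,4S,5R)-3-(2,2-dimethoxyethyl)-4-methyl-3-(prop-2-en-1-yl)-5-(3,4,5-trimethoxyphenyl)oxolan-2-one (allyl trans, acetal arm cis to methyl) | C=CC[C@@]1(CC(OC)OC)[C@H](C)[C@H](c2cc(OC)c(OC)c(OC)c2)OC1=O | intermediate
15 | (2R,3S,4R)-4-(2,2-dimethoxyethyl)-3-methyl-5-methylidene-4-(prop-2-en-1-yl)-2-(3,4,5-trimethoxyphenyl)oxolane | C=CC[C@@]1(CC(OC)OC)[C@H](C)[C@H](c2cc(OC)c(OC)c(OC)c2)OC1=C | intermediate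
16 | (5R,6S,7R)-7-(2,2-dimethoxyethyl)-6-methyl-7-(prop-2-en-1-yl)-5-(3,4,5-trimethoxyphenyl)-4-oxaspiro[2.4]heptane | C=CC[C@@]1(CC(OC)OC)[C@H](C)[C@H](c2cc(OC)c(OC)c(OC)c2)OC13CC3 | intermediate
17 | (2R,3S,3aR,5S)-5,7a-dimethoxy-3-methyl-3a-(prop-2-en-1-yl)-2-(3,4,5-trimethoxyphenyl)octahydro-1-benzofuran (cyclic methyl ketal, C7a not defined) | C=CC[C@]12C[C@@H](OC)CCC1(OC)O[C@@H](c3cc(OC)c(OC)c(OC)c3)[C@H]2C | intermediate
18 | (2R,4S)-2-[(1R,2S)-1-hydroxy-1-(3,4,5-trimethoxyphenyl)propan-2-yl]-4-methoxy-2-(prop-2-en-1-yl)cyclohexan-1-one (2,3-dihydromegaphone) | C=CC[C@]1([C@H](C)[C@@H](O)c2cc(OC)c(OC)c(OC)c2)C[C@@H](OC)CCC1=O | intermediate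
19 | dilithium alkoxide enolate of 18 | C=CC[C@]1([C@H](C)[C@@H](O[Li])c2cc(OC)c(OC)c(OC)c2)C[C@@H](OC)CC=C1O[Li] | intermediate
20 | 6-(phenylselanyl) derivative of 18 (both epimers at the selenium-bearing carbon) | C=CC[C@]1([C@H](C)[C@@H](O)c2cc(OC)c(OC)c(OC)c2)C[C@@H](OC)CC([Se]c3ccccc3)C1=O | intermediate
21 | selenoxide of 20 | C=CC[C@]1([C@H](C)[C@@H](O)c2cc(OC)c(OC)c(OC)c2)C[C@@H](OC)CC([Se](=O)c3ccccc3)C1=O | intermediate
22 | megaphone, (4R,6R)-6-[(1R,2S)-1-hydroxy-1-(3,4,5-trimethoxyphenyl)propan-2-yl]-4-methoxy-6-(prop-2-en-1-yl)cyclohex-2-en-1-one | C=CC[C@]1([C@H](C)[C@@H](O)c2cc(OC)c(OC)c(OC)c2)C[C@@H](OC)C=CC1=O | target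

**Step count and risks**

Total step count: 10. Longest linear sequence: 10 steps (1 to 22).

Steps most likely to fail:

1. Step 9 (Proposed new method). What may go wrong: the cyclopropane may fail to engage through the tight five-centre array; the allyl group may close instead in a Prins reaction; the benzylic C8–O8 bond may ionise, with loss of configuration at C8; adventitious acid may simply protonate the cyclopropane. The fallback uses known chemistry, closes the same C3–C4 bond by an organochromium addition, sets out from 14 and comes back at 22.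
 - Me3SiC≡CLi (THF, −78 °C) adds once to the lactone carbonyl to give hydroxy ynone F1 (in equilibrium with its lactol).
 - tBuMe2SiOTf/2,6-lutidine caps the benzylic hydroxyl to give silyl ether F2.
 - Na2B4O7·10H2O in aqueous methanol removes the alkynyl silyl group to give terminal ynone F3.
 - Aqueous trifluoroacetic acid in CH2Cl2 at 0 °C unveils aldehyde F4.
 - NaI in acetic acid adds HI in anti fashion to give (Z)-β-iodoenone F5.
 - CrCl2 with catalytic NiCl2 (DMF, rt, high dilution) performs an intramolecular Nozaki–Hiyama–Kishi addition of the alkenylchromium to the aldehyde to give hydroxy enone F6; the chair-like closure with the chromium alkoxide equatorial and the allyl group axial should give the 4,6-cis relationship.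
 - Me3OBF4 with 1,8-bis(dimethylamino)naphthalene methylates the allylic hydroxyl to give methyl ether F7.
 - HF·pyridine in THF removes the silyl ether and gives 22.

2. Step 8. What may go wrong: slow methylene transfer to the hindered enol ether, with competing cyclopropanation of the allyl group, or hydrolysis and decomposition of the acid-labile enol ether by the zinc iodide formed. The fallback sets out from 15 and comes back at 16. Dibromocarbene generated under basic phase-transfer conditions (CHBr3, 50% aq. NaOH, BnEt3NCl) adds selectively to the electron-rich enol ether and leaves the acetal and the enol ether free of acid, giving gem-dibromocyclopropane F8. Radical reduction with Bu3SnH (2.5 equiv, high concentration) and azobisisobutyronitrile in toluene at 90 °C removes both bromine atoms and gives 16.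

3. Step 10. What may go wrong: incomplete enolisation because the lithium alkoxide closes onto the ketone as a hemiketalate, or selenenylation of the allyl alkene. The fallback sets out from 18 and comes back at 22 by a Saegusa–Ito dehydrogenation. Me3SiOTf/Et3N (CH2Cl2, 0 °C) gives bis-silyl compound F9 (silyl enol ether towards C2 and silyl ether at O8). Pd(OAc)2 in MeCN at rt effects dehydrosilylation to enone silyl ether F10. Dilute citric acid in methanol frees the hydroxyl and gives 22.

**Further compounds**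

F1 | step 9 | (4R)-4-(2,2-dimethoxyethyl)-4-[(1R,2S)-1-hydroxy-1-(3,4,5-trimethoxyphenyl)propan-2-yl]-1-(trimethylsilyl)hept-6-en-1-yn-3-one | C=CC[C@](C(=O)C#C[Si](C)(C)C)([C@H](C)[C@@H](O)c1cc(OC)c(OC)c(OC)c1)CC(OC)OC
F2 | step 9 | tert-butyldimethylsilyl ether of F1 | C=CC[C@](C(=O)C#C[Si](C)(C)C)([C@H](C)[C@@H](O[Si](C)(C)C(C)(C)C)c1cc(OC)c(OC)c(OC)c1)CC(OC)OC
F3 | step 9 | (4R)-4-[(1R,2S)-1-{[tert-butyl(dimethyl)silyl]oxy}-1-(3,4,5-trimethoxyphenyl)propan-2-yl]-4-(2,2-dimethoxyethyl)hept-6-en-1-yn-3-one | C=CC[C@](C(=O)C#C)([C@H](C)[C@@H](O[Si](C)(C)C(C)(C)C)c1cc(OC)c(OC)c(OC)c1)CC(OC)OC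
F4 | step 9 | (3R)-3-[(1R,2S)-1-{[tert-butyl(dimethyl)silyl]oxy}-1-(3,4,5-trimethoxyphenyl)propan-2-yl]-4-oxo-3-(prop-2-en-1-yl)hex-5-ynal | C=CC[C@](C(=O)C#C)([C@H](C)[C@@H](O[Si](C)(C)C(C)(C)C)c1cc(OC)c(OC)c(OC)c1)CC=O
F5 | step 9 | (3R,5Z)-3-[(1R,2S)-1-{[tert-butyl(dimethyl)silyl]oxy}-1-(3,4,5-trimethoxyphenyl)propan-2-yl]-6-iodo-4-oxo-3-(prop-2-en-1-yl)hex-5-enal | C=CC[C@](C(=O)/C=C\I)([C@H](C)[C@@H](O[Si](C)(C)C(C)(C)C)c1cc(OC)c(OC)c(OC)c1)CC=O
F6 | step 9 | (4R,6R)-6-[(1R,2S)-1-{[tert-butyl(dimethyl)silyl]oxy}-1-(3,4,5-trimethoxyphenyl)propan-2-yl]-4-hydroxy-6-(prop-2-en-1-yl)cyclohex-2-en-1-one | C=CC[C@]1([C@H](C)[C@@H](O[Si](C)(C)C(C)(C)C)c2cc(OC)c(OC)c(OC)c2)C[C@@H](O)C=CC1=O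
F7 | step 9 | megaphone tert-butyldimethylsilyl ether | C=CC[C@]1([C@H](C)[C@@H](O[Si](C)(C)C(C)(C)C)c2cc(OC)c(OC)c(OC)c2)C[C@@H](OC)C=CC1=O
F8 | step 8 | (5R,6S,7R)-1,1-dibromo-7-(2,2-dimethoxyethyl)-6-methyl-7-(prop-2-en-1-yl)-5-(3,4,5-trimethoxyphenyl)-4-oxaspiro[2.4]heptane (both configurations at the spiro carbon) | C=CC[C@@]1(CC(OC)OC)[C@H](C)[C@H](c2cc(OC)c(OC)c(OC)c2)OC13CC3(Br)Br
F9 | step 10 | bis(trimethylsilyl) derivative of 18 (silyl enol ether at C1, silyl ether at O8) | C=CC[C@]1([C@H](C)[C@@H](O[Si](C)(C)C)c2cc(OC)c(OC)c(OC)c2)C[C@@H](OC)CC=C1O[Si](C)(C)C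
F10 | step 10 | megaphone trimethylsilyl ether | C=CC[C@]1([C@H](C)[C@@H](O[Si](C)(C)C)c2cc(OC)c(OC)c(OC)c2)C[C@@H](OC)C=CC1=O
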